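## The problem

Daucane numbering is used throughout (C1 quaternary and methyl-bearing, C2, C3, C4 isopropyl carbinol, C5 fusion CH, C6, C7, C8 methyl-bearing, C9, C10). The six-membered-ring intermediates simply lack C9.

- The target 21 is a daucane diester: a cyclopentane (C1–C5) fused along C1–C5 to a cycloheptene (C1, C5–C10). Reading the stereodescriptors shows the fusion is cis, with the C1 methyl and H5 on the same face.
- Five stereocentres sit around the fusion: C1, C5, the tertiary carbinol C4, and the secondary carbinols C6 and C10 (1R,4S,5S,6R,10S).
- On the folded cis bicycle the face carrying the C1 methyl and H5 is convex ("exo"). The C4 hydroxyl is exo; the C6 and C10 oxygens are on the concave ("endo") face. The fusion can therefore direct all three if an oxidant reaches C3=C4, and hydride reaches C6 and C10, from the exo face.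
- Three oxygens must be told apart: a free tertiary alcohol, a 4-hydroxybenzoate at C6, and an isovalerate at the allylic, neopentyl C10. The two secondary hydroxyls therefore have to appear at different times.
- The allylic ester (ionisation), the tertiary alcohol (dehydration), the free phenol and both esters (base, hydride) rule out harsh conditions late. Early on, H5 is α to a ketone and allylic to the cyclopentene, so it is labile until C6 is reduced.
- The enabling feature: C10, C1(CH3), C5, C6, C7 and C8(CH3) are the six ring carbons, two methyls and two oxygens of 2,6-dimethyl-1,4-benzoquinone. C1 and C5 are the two ends of one quinone alkene, so C2–C3–C4 can be annulated across it; the seven-membered ring is the one-carbon homologue, with C9 inserted between C8 and C10.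

## Retrosynthesis

**Ester bonds (21 ⇐ 20 ⇐ 18 + 19; 18 ⇐ 17 ⇐ 15 + 16).** The two acyl C–O bonds are cut last. A statistical acylation of a 6,10-diol would not discriminate, so C6–OH is carried as a triisopropylsilyl ether from early on and C10–OH is generated last. Diol 15 then takes the isovaleryl group from 16 at C10 only (the tertiary C4–OH is inert); desilylation gives 18, and the aroyl group comes from 4-acetoxybenzoyl chloride 19. The phenol acetate in 20 is the only protecting group on the acyl side and is removed under neutral conditions.

**C10–H and C3–H (15 ⇐ 14).** Both hydrides are delivered in one operation to epoxy-enone 14: 1,2-reduction of the enone and opening of the epoxide at C3. Esters cannot be present at that point, which fixes the order above. The precursor has one stereocentre fewer at C10, and the C4 configuration is already locked in the epoxide.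

**C9 (14 ⇐ 13 ⇐ 11 via 12 ⇐ 10).** The C8–C9 and C9–C10 bonds are cut as a one-carbon ring expansion. Because C1 is quaternary, the C10 ketone can enolise only towards C8, so silyl enol ether 11 is regiodefined. Dibromocarbene addition and opening of cyclopropane 12 give bromo-enone 13, which is debrominated to 14. A direct annulation onto a seven-membered acceptor would need a tropone-like partner with no comparable symmetry or availability. The forward step needs the enol ether to be the only carbene acceptor, hence the epoxide is installed first.

**Epoxide, silicon and C6–H (10 ⇐ 9 ⇐ 8 ⇐ 7 ⇐ 6).** The epoxide oxygen is removed to give alkene 9 and the alkene is traced to vinylsilane 8. The silyl ether and the C6–H bond are then cut back to ene-dione 6. The forward order is: reduce C6 first (so H5 is no longer enolisable), protect, protodesilylate, then epoxidise on the exo face. Each change is a single functional-group operation controlled by the cis fusion.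

**Cyclopentene (6 ⇐ 4 + 5).** C1–C2 and C4–C5 are cut together. This (3+2) cut removes one ring, the quaternary centre and both fusion stereocentres at once and leads to allenylsilane 4 and achiral quinone 5. Cutting C2–C3 or C3–C4 would leave the quaternary centre to be made separately. The forward reaction must attack the methyl-bearing quinone carbon, close the ring rather than lose silicon, and select one enantiotopic face.

**Allene (4 ⇐ 2 + 3; 2 ⇐ 1).** The C4–isopropyl bond is cut by SN2′ substitution of propargylic mesylate 2 with the organocopper reagent from 3. Mesylate 2 comes from commercial alcohol 1.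

## Roads not taken

**Alternative 1: double allylation (4+3) of a cyclopentane cis-dialdehyde.**
- Cut: C9–C10 and C6–C7. Precursors are the cis-dialdehyde A1 (C4 as dioxolane) and 3-chloro-2-(chloromethyl)prop-1-ene A2. Indium metal would add the bis-allyl unit to both aldehydes and close the seven-membered ring as the 8-methylene 6,10-diol A3.
- Merits: the seven-membered ring, both carbinol oxygens and a C8 alkene precursor arrive in one step. No ring expansion and no halogen to remove. In ring-forming economy it is better than the chosen plan.
- Weak points for this target: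
  - A1 is itself the hard part: a quaternary C1 bearing a formyl group cis to an epimerisable α-formyl at C5, needing its own enantioselective synthesis.
  - Two carbinol centres form under weak control, the second in a seven-membered closure, and both must come out endo.
  - The two hydroxyls appear together, so they must be differentiated afterwards for two different esters.
  - Isomerising the exocyclic alkene to C8=C9 rather than C7=C8 has no obvious bias.
  - An isopropyl nucleophile would add to the C4 ketone from the exo face and place the hydroxyl endo, the wrong C4 epimer.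
- Comparison: the chosen plan spends three steps on C9 but takes six ring carbons and both methyls from 5, creates C6–OH and C10–OH at different times, and sets C4 by exo epoxidation in the required sense.

**Alternative 2: Prins–pinacol ring-enlarging cyclopentane annulation.**
- Cut: C2–C3 plus the C1–C5 bond formed by 1,2-shift. SnCl4 would ionise the acetal of the cyclohexyl substrate A4; the isopropenyl terminus attacks the oxocarbenium ion, and the C1 cation triggers migration of C5 from C10 to C1, giving the cis-fused 3-methoxy-hydroazulen-10-one A5.
- Merits: quaternary C1, the cis fusion, the cyclopentane and the ring-enlarged ketone all form in one mechanistically secure step. For fusion stereochemistry and for regiochemical certainty it is stronger than the chosen key step.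
- Weak points for this target:
  - A4 needs three stereocentres (C4, C5, C6) set beforehand.
  - A5 carries a C3 methoxy group the target lacks, and C4 is a methine without oxygen. Methanol must be eliminated and the hydroxyl introduced, which lands on the same epoxide end-game after extra steps.
  - The C8 methyl and the C8=C9 alkene are absent and must be built from the C10 ketone by dehydrogenation, methyl addition and re-oxidation.
- Comparison: the chosen plan carries a regiochemical risk this route does not have. Against that, after step 3 it holds every carbon except C9, with both methyls and both ring oxygens at the right atoms.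

**Alternative 3: Buchner ring expansion of a 4,7-dimethoxyindane.**
- Cut: C8–C9 and C7–C8. The rhodium carbenoid from ethyl diazoacetate A7 and Rh2(O2CCH3)4 would cyclopropanate the only unsubstituted arene bond of indane A6 (which already holds the silylated C4 carbinol). Norcaradiene opening gives cycloheptatriene ester A8.
- Merits: the seven-membered ring comes from a flat arene in one catalytic step; C6 and C10 are oxygenated as enol ethers and the C4 carbinol is present from the start. This is the shortest access to the hydroazulene skeleton.
- Weak points for this target: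
  - C1 and C5 are both sp2 in A8. The quaternary methyl and the cis H5 still have to be installed on a tetrasubstituted alkene, steered only by the remote C4 centre.
  - After enol-ether hydrolysis the C4 silyloxy group is β to the C5 enolate carbon and can be eliminated.
  - The ester carbon at C8 needs several steps to become a methyl group.
  - 1,5-Hydrogen shifts in the cycloheptatriene can scramble alkene positions.
- Comparison: it is faster to a seven-membered ring than the chosen plan, but it leaves the hardest stereochemical problem (C1 and the cis fusion) unsolved. The chosen plan solves that first and uses it to control C4, C6 and C10.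

Key step: step 3

Remarks on the chemistry:
- The cis fusion and the exo/endo assignments above are read from the target's stereodescriptors.
- The phenol is carried as its acetate.
- The (S)-catalyst in step 3 is chosen from the accepted binding model for quinones; the sense must be confirmed on 6, and the (R)-catalyst is used if 6 proves antipodal.

## Route

Step 1
Reactants: 1 3-(trimethylsilyl)prop-2-yn-1-ol
Product: 2 3-(trimethylsilyl)prop-2-yn-1-yl methanesulfonate
Conditions: CH3SO2Cl, N(C2H5)3, CH2Cl2, −20 → 0 °C
Reagents that add atoms: methanesulfonyl chloride, CS(=O)(=O)Cl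
Why: Standard sulfonylation of a primary propargylic alcohol; no stereocentre is involved and the C–Si bond is untouched.

Step 2
Reactants: 2 3-(trimethylsilyl)prop-2-yn-1-yl methanesulfonate; 3 isopropylmagnesium chloride, (CH3)2CHMgCl
Product: 4 trimethyl(4-methylpenta-1,2-dien-3-yl)silane
Conditions: CuBr, LiBr, THF, −78 °C → rt
Reagents that add atoms: none
Why: SN2′ substitution of a propargylic sulfonate by the organocopper reagent formed from 3 and CuBr; attack at the silyl-bearing alkyne carbon gives the 1-isopropyl-1-silylallene, the established route to 1-alkyl-1-(trimethylsilyl)allenes.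

Step 3
Reactants: 4 trimethyl(4-methylpenta-1,2-dien-3-yl)silane; 5 2,6-dimethyl-1,4-benzoquinone
Product: 6 (3aR,7aR)-6,7a-dimethyl-3-(propan-2-yl)-2-(trimethylsilyl)-3a,7a-dihydro-1H-indene-4,7-dione (cis-fused; daucane C1 and C5)
Conditions: (S)-1-(2-methylphenyl)-3,3-diphenyltetrahydro-1H,3H-pyrrolo[1,2-c][1,3,2]oxazaborole (20 mol %), HN(SO2CF3)2 (20 mol %), 4 (1.1 equiv), CH2Cl2, −78 → −40 °C
Reagents that add atoms: none
Why: Proposed new method: the cationic boron Lewis acid binds the carbonyl of 5 that becomes C6 (flanked by two CH groups and the more basic oxygen because both methyls are β to it), so the CH2 terminus of 4 adds to the methyl-bearing β-carbon (C1–C2), the β-silyl vinyl cation undergoes a 1,2-silyl shift, and the boron enolate carbon C5 closes on the new vinyl cation at C4 (C4–C5). The closest known reaction type is the TiCl4-promoted (trimethylsilyl)allene cyclopentene annulation of enones (Danheiser annulation), combined with the known use of such oxazaborolidinium salts for enantioselective cycloadditions of quinones; an allenylsilane has not been annulated onto a quinone, nor enantioselectively. The cyclopentene closes by collapse of the enolate carbon onto a linear vinyl cation whose empty orbital lies in the plane of the forming ring (formally 5-endo), an ionic closure without geometric restriction. C1 is set in the first C–C bond formation by the catalyst: in the two-point binding model (B–O coordination plus a C–H···O contact from the flanking CH) one aryl group covers one face of the bound enone and the Re face of the methyl-bearing carbon stays open, which corresponds to 1R. C5 follows from C1 because the three-atom tether can reach only the same face, so the fusion can only be cis. The step needs attack at the methyl-bearing rather than the unsubstituted carbon, which activation through the unhindered carbonyl secures by making the methyl-bearing carbon the β-position of the activated enone. It needs ring closure rather than desilylative propargylation, which the non-nucleophilic N(SO2CF3)2 counter-ion favours. It needs a single annulation, which the near-stoichiometric amount of 4 and the more hindered carbonyls of 6 favour.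

Step 4
Reactants: 6 cis-fused silylcyclopentene ene-dione
Product: 7 C6 alcohol: the C6 carbonyl of 6 (next to H5) reduced to CH–OH, hydroxyl endo (anti to H5 and to the C1 methyl); C10 enone, vinylsilane and fusion unchanged
Conditions: NaBH4, CeCl3·7H2O, CH3OH, −78 °C
Reagents that add atoms: none
Why: Luche 1,2-reduction; the C6 carbonyl (flanked by C5–H) is far more accessible than C10 (flanked by quaternary C1 and the C8 methyl), and hydride arrives on the exo face, anti to the cyclopentene and its isopropyl group, so the 6-hydroxyl is endo; H5 thereby ceases to be enolisable.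

Step 5
Reactants: 7 C6 alcohol
Product: 8 C6 triisopropylsilyl ether of 7
Conditions: TIPSOTf, 2,6-lutidine, CH2Cl2, −78 → 0 °C
Reagents that add atoms: triisopropylsilyl trifluoromethanesulfonate, CC(C)[Si](OS(=O)(=O)C(F)(F)F)(C(C)C)C(C)C
Why: Silyl triflate silylation of a hindered secondary alcohol under non-basic conditions that leave the γ-oxygenated enone intact; the triisopropylsilyl group is chosen to survive the acid of step 6, the base of step 9 and the hydride of step 11.

Step 6
Reactants: 8 C6 triisopropylsilyl ether
Product: 9 desilylated cyclopentene: C3–H in place of C3–Si(CH3)3, C3=C4 alkene with isopropyl on C4 retained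
Conditions: CF3CO2H, CH2Cl2, 0 °C → rt
Reagents that add atoms: none
Why: Protodesilylation of a vinylsilane: ipso protonation at C3 gives the tertiary β-silyl cation at C4 and loss of silicon regenerates the C3=C4 alkene in place; it is done only after C6 is reduced, so no β,γ- to α,β-enone isomerisation through C5 is possible.

Step 7
Reactants: 9 desilylated cyclopentene
Product: 10 C3,C4-epoxide of 9, epoxide oxygen exo (syn to the C1 methyl and H5), isopropyl on C4 endo
Conditions: 3-ClC6H4CO3H, NaHCO3, CH2Cl2, 0 °C
Reagents that add atoms: 3-chloroperoxybenzoic acid, OOC(=O)c1cccc(Cl)c1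
Why: Prilezhaev epoxidation; the electron-poor enone alkene is inert and the endo face of the cyclopentene is blocked by the six-membered ring and its silyloxy group, so oxygen is delivered exo and fixes the C4 configuration; the epoxide also removes the only alkene that could compete for dibromocarbene in step 9.

Step 8
Reactants: 10 epoxy-enone
Product: 11 triethylsilyl enol ether C10(OSi(C2H5)3)=C8(CH3), C7 now CH2
Conditions: (C2H5)3SiH, RhCl(P(C6H5)3)3 (cat.), THF, 50 °C
Reagents that add atoms: triethylsilane, CC[SiH](CC)CC
Why: Rhodium-catalysed 1,4-hydrosilylation of an enone with a monohydrosilane, which gives the silyl enol ether directly; hydrogen goes to C7 and silicon to the C10 oxygen, and because C1 is quaternary this is the only enol ether the ketone can form.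

Step 9
Reactants: 11 triethylsilyl enol ether
Product: 13 9-bromo-cyclohept-8-en-10-one: seven-membered ring with C10=O, C9–Br, C8(CH3)=C9, epoxide and silyl ether unchanged, via dibromocyclopropane 12 (not isolated)
Conditions: CHBr3, KOC(CH3)3, hexane, −20 °C → rt
Reagents that add atoms: bromoform, BrC(Br)Br
Why: Dibromocarbene adds to the electron-rich enol ether (no other alkene is present), and the siloxy-gem-dibromocyclopropane opens by disrotatory electrocyclic cleavage of the C8–C10 bond with loss of bromide and of the silyl group, the known halocarbene ring expansion of silyl enol ethers to 2-bromocycloalkenones; this inserts C9.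

Step 10
Reactants: 13 9-bromo-enone
Product: 14 epoxy-cycloheptenone: C10=O, C8(CH3)=C9H
Conditions: (C4H9)3SnH, Pd(P(C6H5)3)4 (cat.), THF, rt
Reagents that add atoms: none
Why: Palladium-catalysed hydrostannolysis of a vinyl bromide: zerovalent palladium inserts into the activated C–Br bond of the α-bromo-enone, tin hydride transfers hydrogen and reductive elimination gives the enone; the β,β-disubstituted enone is not reduced further without an acid additive.

Step 11
Reactants: 14 epoxy-cycloheptenone
Product: 15 4,10-diol: tertiary C4–OH exo, C3 now CH2, secondary allylic C10–OH endo, C6 silyl ether retained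
Conditions: LiAlH4, THF, −20 °C, then reflux
Reagents that add atoms: none
Why: LiAlH4 reduces the β,β-disubstituted enone 1,2 and opens the trisubstituted epoxide by SN2 attack at the secondary carbon C3, leaving the C4–O bond and its configuration intact; hydride should reach C10 from the exo face because the endo face is screened by the cyclopentane and the endo silyloxy group at C6, placing the 10-hydroxyl endo.

Step 12
Reactants: 15 4,10-diol; 16 3-methylbutanoyl chloride (isovaleryl chloride)
Product: 17 C10 isovalerate of 15 (C4–OH free, C6 silyl ether)
Conditions: pyridine, 4-(dimethylamino)pyridine (cat.), CH2Cl2, 0 °C → rt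
Reagents that add atoms: none
Why: Nucleophile-catalysed acylation of the secondary allylic alcohol; the tertiary, isopropyl-flanked C4 hydroxyl does not acylate under these conditions, so no protection is needed.

Step 13
Reactants: 17 C10 isovalerate
Product: 18 C6 alcohol: 10-isovaleryloxy-4,6-diol
Conditions: HF·pyridine, pyridine, THF, 0 °C → rt
Reagents that add atoms: none
Why: Fluoride cleavage of the Si–O bond under buffered, non-basic conditions, which avoids hydrolysis or migration of the isovalerate and is too mild to ionise the allylic ester or dehydrate the tertiary alcohol.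

Step 14
Reactants: 18 C6 alcohol; 19 4-acetoxybenzoyl chloride
Product: 20 C6 4-acetoxybenzoate, C10 isovalerate, C4–OH free
Conditions: N(C2H5)3, 4-(dimethylamino)pyridine, CH2Cl2, rt
Reagents that add atoms: none
Why: Nucleophile-catalysed acylation of the only remaining acylatable hydroxyl (C6–OH; C4–OH is tertiary); the phenol is masked as its acetate so that the acid chloride cannot oligomerise.

Step 15
Reactants: 20 C6 4-acetoxybenzoate
Product: 21 target: (1R,4S,5S,6R,10S)-4-hydroxy-10-(3-methylbutanoyloxy)dauc-8-en-6-yl 4-hydroxybenzoate; as an azulene, (3S,3aS,4R,8S,8aR)-3-hydroxy-6,8a-dimethyl-8-[(3-methylbutanoyl)oxy]-3-(propan-2-yl)-1,2,3,3a,4,5,8,8a-octahydroazulen-4-yl 4-hydroxybenzoate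
Conditions: ammonium acetate, CH3OH/H2O (4:1), rt
Reagents that add atoms: none
Why: Chemoselective neutral methanolysis of an aryl acetate, whose phenoxide leaving group makes it far more labile than the two hindered alkyl esters; no stereocentre is touched.

## Compound list

1 | 3-(trimethylsilyl)prop-2-yn-1-ol | C[Si](C)(C)C#CCO | starting material
2 | 3-(trimethylsilyl)prop-2-yn-1-yl methanesulfonate | C[Si](C)(C)C#CCOS(C)(=O)=O | intermediate
3 | isopropylmagnesium chloride, (CH3)2CHMgCl | CC(C)[Mg]Cl | starting material
4 | trimethyl(4-methylpenta-1,2-dien-3-yl)silane | C=C=C([Si](C)(C)C)C(C)C | intermediate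
5 | 2,6-dimethyl-1,4-benzoquinone | CC1=CC(=O)C=C(C)C1=O | starting material
6 | (3aR,7aR)-6,7a-dimethyl-3-(propan-2-yl)-2-(trimethylsilyl)-3a,7a-dihydro-1H-indene-4,7-dione (cis-fused) | CC=1C(=O)[C@]2(C)CC([Si](C)(C)C)=C(C(C)C)[C@@H]2C(=O)C=1 | intermediate
7 | C6 alcohol of 6, 6-OH endo (anti to H5 and the C1 methyl), C10 enone retained | CC=1C(=O)[C@]2(C)CC([Si](C)(C)C)=C(C(C)C)[C@@H]2[C@H](O)C=1 | intermediate
8 | C6 triisopropylsilyl ether of 7 | CC=1C(=O)[C@]2(C)CC([Si](C)(C)C)=C(C(C)C)[C@@H]2[C@H](O[Si](C(C)C)(C(C)C)C(C)C)C=1 | intermediate
9 | C3-desilylated 8 (C3=C4 alkene, isopropyl on C4) | CC=1C(=O)[C@]2(C)CC=C(C(C)C)[C@@H]2[C@H](O[Si](C(C)C)(C(C)C)C(C)C)C=1 | intermediate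
10 | C3,C4-exo-epoxide of 9 (oxygen syn to the C1 methyl and H5) | CC=1C(=O)[C@]2(C)C[C@H]3O[C@@]3(C(C)C)[C@@H]2[C@H](O[Si](C(C)C)(C(C)C)C(C)C)C=1 | intermediate
11 | triethylsilyl enol ether C10(OSiEt3)=C8(CH3) of the C7,C8-reduced ketone | CC1=C(O[Si](CC)(CC)CC)[C@]2(C)C[C@H]3O[C@@]3(C(C)C)[C@@H]2[C@H](O[Si](C(C)C)(C(C)C)C(C)C)C1 | intermediate
12 | dibromocyclopropane across C8–C10 (CBr2 = C9; C8/C10 configuration undefined, both converge) | CC12C(Br)(Br)C1(O[Si](CC)(CC)CC)[C@]3(C)C[C@H]4O[C@@]4(C(C)C)[C@@H]3[C@H](O[Si](C(C)C)(C(C)C)C(C)C)C2 | intermediate (not isolated)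
13 | 9-bromo-3,4-epoxy-6-(triisopropylsilyloxy)dauc-8-en-10-one (cis-fused) | CC1=C(Br)C(=O)[C@]2(C)C[C@H]3O[C@@]3(C(C)C)[C@@H]2[C@H](O[Si](C(C)C)(C(C)C)C(C)C)C1 | intermediate
14 | 3,4-epoxy-6-(triisopropylsilyloxy)dauc-8-en-10-one (cis-fused) | CC1=CC(=O)[C@]2(C)C[C@H]3O[C@@]3(C(C)C)[C@@H]2[C@H](O[Si](C(C)C)(C(C)C)C(C)C)C1 | intermediate
15 | 6-(triisopropylsilyloxy)dauc-8-ene-4,10-diol (4-OH exo, 10-OH endo) | CC1=C[C@H](O)[C@]2(C)CC[C@](O)(C(C)C)[C@@H]2[C@H](O[Si](C(C)C)(C(C)C)C(C)C)C1 | intermediate
16 | 3-methylbutanoyl chloride | CC(C)CC(=O)Cl | starting material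
17 | C10 isovalerate of 15 | CC1=C[C@H](OC(=O)CC(C)C)[C@]2(C)CC[C@](O)(C(C)C)[C@@H]2[C@H](O[Si](C(C)C)(C(C)C)C(C)C)C1 | intermediate
18 | 10-(3-methylbutanoyloxy)dauc-8-ene-4,6-diol | CC1=C[C@H](OC(=O)CC(C)C)[C@]2(C)CC[C@](O)(C(C)C)[C@@H]2[C@H](O)C1 | intermediate
19 | 4-acetoxybenzoyl chloride | CC(=O)Oc1ccc(C(=O)Cl)cc1 | starting material
20 | C6 4-acetoxybenzoate of 18 | CC1=C[C@H](OC(=O)CC(C)C)[C@]2(C)CC[C@](O)(C(C)C)[C@@H]2[C@H](OC(=O)c2ccc(OC(C)=O)cc2)C1 | intermediate
21 | (1R,4S,5S,6R,10S)-4-hydroxy-10-(3-methylbutanoyloxy)dauc-8-en-6-yl 4-hydroxybenzoate | CC1=C[C@H](OC(=O)CC(C)C)[C@]2(C)CC[C@](O)(C(C)C)[C@@H]2[C@H](OC(=O)c2ccc(O)cc2)C1 | target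

## Step count and least certain steps

Total: 15 steps. Longest linear sequence: 15 steps (1 → 21); 13 steps from quinone 5.

**Step 3 (key step).**
- What may go wrong: addition at the unsubstituted quinone carbon or at a carbonyl instead of the methyl-bearing carbon; loss of silicon before ring closure, giving open-chain propargylation; poor turnover or weak facial discrimination, because the chiral boron acid is a weaker promoter than TiCl4; a second annulation on 6. A stronger activation of the same oxazaborolidine (AlBr3 in place of the imide acid) is the first adjustment.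
- Fallback (known reaction types only; sets out from 5, returns at 9): the two ring bonds are made one at a time.
  - Reduction of 5 with Na2S2O4 gives 2,6-dimethylbenzene-1,4-diol F1. Its unhindered hydroxyl is methylated (CH3I, K2CO3) to 4-methoxy-2,6-dimethylphenol F2. Oxidation with PhI(O2CCH3)2 in CH3OH gives the quinone monoketal 4,4-dimethoxy-2,6-dimethylcyclohexa-2,5-dien-1-one F3.
  - The alkylating agent 1-bromo-4-methylpent-2-yne F4 is made from 4-methylpent-2-yn-1-ol and PBr3.
  - Conjugate reduction of F3 with LiBH(sec-C4H9)3 and alkylation of the enolate at its methyl-bearing carbon with F4 form the quaternary C1 and the C1–C2 bond in racemic 4,4-dimethoxy-2,6-dimethyl-6-(4-methylpent-2-yn-1-yl)cyclohex-2-en-1-one F5.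
  - Aqueous acid gives racemic 2,6-dimethyl-6-(4-methylpent-2-yn-1-yl)cyclohex-2-ene-1,4-dione F6. Kinetic deprotonation at C5 (LiN(Si(CH3)3)2, tert-butyldimethylsilyl chloride) gives the cross-conjugated tert-butyldimethylsilyl dienol ether F7.
  - (C6H5)3PAuCl/AgBF4 (monovalent gold) in CH2Cl2/CH3OH closes C4–C5 by 5-endo-dig carbocyclisation (Conia-ene type) to the racemic cis-fused ene-dione F8, the desilylated counterpart of 6.
  - Luche reduction as in step 4 gives the racemic C6 alcohol F9. Preparative chromatography on a chiral stationary phase gives the enantiomer with the C1, C5 and C6 configuration of 7, the resolved C6 alcohol F10. Silylation as in step 5 gives 9.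
  - The cost is about seven extra steps and half of the material at the resolution.

**Step 6 (protodesilylation).**
- What may go wrong: acid-induced migration of the C3=C4 alkene or rearrangement of the C4 cation, and partial loss of the silyl ether.
- Fallback (sets out from 8, returns at 9): replace protonation by halogen. ipso-Iododesilylation with N-iodosuccinimide gives the C3 vinyl iodide F11. Hydrodeiodination with (C4H9)3SnH and Pd(P(C6H5)3)4 then gives 9, with no carbocation exposed to acid.

**Step 9 (ring expansion).**
- What may go wrong: slow carbene addition to the hindered, tetrasubstituted enol ether next to quaternary C1; hydrolysis of the enol ether back to the ketone; a cyclopropane that does not open cleanly; attack of the silyl bromide formed on the epoxide.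
- Fallback (sets out from 11, returns at 14, which also bypasses step 10): Saegusa–Ito homologation. Cyclopropanation with Zn(C2H5)2/CH2I2 gives the siloxycyclopropane F12. FeCl3 in DMF/pyridine cleaves the C8–C10 bond through the alkoxy radical and the tertiary C8 radical to the 8-chloro-cycloheptanone F13. Sodium acetate in CH3OH eliminates HCl to give enone 14.

**Step 11 (double reduction).**
- What may go wrong: hydride delivery to the wrong face of C10, because the C1 methyl sits on the exo face next to the carbonyl; and sluggish opening of the hindered epoxide, whose C3 must be attacked from the endo face.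
- Fallback (sets out from 14, returns at 15): separate the two reductions and put C10 under reagent control. Corey–Bakshi–Shibata reduction with (R)-1-methyl-3,3-diphenyltetrahydro-1H,3H-pyrrolo[1,2-c][1,3,2]oxazaborole and catecholborane treats the quaternary C1 side as the large group and gives the epoxy allylic alcohol F14 with the 10S hydroxyl. LiBH(C2H5)3 then opens the epoxide at C3 to give 15.

## Further compounds

F1 | step 3 | 2,6-dimethylbenzene-1,4-diol | Cc1cc(O)cc(C)c1O
F2 | step 3 | 4-methoxy-2,6-dimethylphenol | COc1cc(C)c(O)c(C)c1
F3 | step 3 | 4,4-dimethoxy-2,6-dimethylcyclohexa-2,5-dien-1-one | COC1(OC)C=C(C)C(=O)C(C)=C1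
F4 | step 3 | 1-bromo-4-methylpent-2-yne | CC(C)C#CCBr
F5 | step 3 | 4,4-dimethoxy-2,6-dimethyl-6-(4-methylpent-2-yn-1-yl)cyclohex-2-en-1-one (racemic) | COC1(OC)C=C(C)C(=O)C(C)(CC#CC(C)C)C1
F6 | step 3 | 2,6-dimethyl-6-(4-methylpent-2-yn-1-yl)cyclohex-2-ene-1,4-dione (racemic) | CC1=CC(=O)CC(C)(CC#CC(C)C)C1=O
F7 | step 3 | 4-(tert-butyldimethylsilyloxy)-2,6-dimethyl-6-(4-methylpent-2-yn-1-yl)cyclohexa-2,4-dien-1-one (racemic) | CC1=CC(O[Si](C)(C)C(C)(C)C)=CC(C)(CC#CC(C)C)C1=O
F8 | step 3 | cis-6,7a-dimethyl-3-(propan-2-yl)-3a,7a-dihydro-1H-indene-4,7-dione (racemate, both enantiomers written) | CC=1C(=O)[C@]2(C)CC=C(C(C)C)[C@@H]2C(=O)C=1.CC=1C(=O)[C@@]2(C)CC=C(C(C)C)[C@H]2C(=O)C=1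
F9 | step 3 | C6 alcohol of F8, 6-OH endo (racemate, both enantiomers written) | CC=1C(=O)[C@]2(C)CC=C(C(C)C)[C@@H]2[C@H](O)C=1.CC=1C(=O)[C@@]2(C)CC=C(C(C)C)[C@H]2[C@@H](O)C=1
F10 | step 3 | resolved C6 alcohol (desilylated counterpart of 7) | CC=1C(=O)[C@]2(C)CC=C(C(C)C)[C@@H]2[C@H](O)C=1
F11 | step 6 | C3 vinyl iodide corresponding to 8 | CC=1C(=O)[C@]2(C)CC(I)=C(C(C)C)[C@@H]2[C@H](O[Si](C(C)C)(C(C)C)C(C)C)C=1
F12 | step 9 | siloxycyclopropane across C8–C10 (CH2 = C9) | CC12CC1(O[Si](CC)(CC)CC)[C@]3(C)C[C@H]4O[C@@]4(C(C)C)[C@@H]3[C@H](O[Si](C(C)C)(C(C)C)C(C)C)C2
F13 | step 9 | 8-chloro-3,4-epoxy-6-(triisopropylsilyloxy)daucan-10-one | CC1(Cl)CC(=O)[C@]2(C)C[C@H]3O[C@@]3(C(C)C)[C@@H]2[C@H](O[Si](C(C)C)(C(C)C)C(C)C)C1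
F14 | step 11 | 3,4-epoxy-6-(triisopropylsilyloxy)dauc-8-en-10-ol (10-OH endo) | CC1=C[C@H](O)[C@]2(C)C[C@H]3O[C@@]3(C(C)C)[C@@H]2[C@H](O[Si](C(C)C)(C(C)C)C(C)C)C1
A1 | alternative 1 | cis-1,2-diformyl-1-methylcyclopentane with C4 as dioxolane | O=C[C@]1(C)CCC2(OCCO2)[C@@H]1C=O
A2 | alternative 1 | 3-chloro-2-(chloromethyl)prop-1-ene | C=C(CCl)CCl
A3 | alternative 1 | 8-methylene bicyclic 6,10-diol (C4 dioxolane) | C=C1C[C@H](O)[C@]2(C)CCC3(OCCO3)[C@@H]2[C@H](O)C1
A4 | alternative 2 | Prins–pinacol substrate: 1-isopropenyl-1-(triethylsilyloxy)cyclohexane with C6 silyl ether and C4–C3 dimethyl acetal side chain (carbinol configuration immaterial) | C=C(C)C1(O[Si](CC)(CC)CC)CCC[C@@H](O[Si](C)(C)C(C)(C)C)[C@H]1[C@H](C(C)C)C(OC)OC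
A5 | alternative 2 | cis-fused 3-methoxy-hydroazulen-10-one | C1CC(=O)[C@]2(C)C[C@@H](OC)[C@@H](C(C)C)[C@@H]2[C@H](O[Si](C)(C)C(C)(C)C)C1
A6 | alternative 3 | 1-isopropyl-4,7-dimethoxy-1-(triethylsilyloxy)indane | COc1ccc(OC)c2c1CC[C@]2(O[Si](CC)(CC)CC)C(C)C
A7 | alternative 3 | ethyl diazoacetate | CCOC(=O)C=[N+]=[N-]
A8 | alternative 3 | ethyl 1-isopropyl-4,8-dimethoxy-1-(triethylsilyloxy)-1,2,3,6-tetrahydroazulene-6-carboxylate | CCOC(=O)[C@H]1C=C(OC)C2=C(C(OC)=C1)[C@@](O[Si](CC)(CC)CC)(C(C)C)CC2
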